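**Retrosynthetic overview**

- Kweichowenol B ⇐ Si–O cleavage ⇐ one-flask perbenzoic acid oxidation of a bis-silylated trans-1,2-dihydrodiol of benzyl benzoate: the second oxirane (C4–C5) is opened at allylic C4 by the benzoic acid the peracid leaves behind.
- Dihydrodiol diene ⇐ Br2 addition and double E2 on the cyclohex-3-ene trans-diol.
- trans-Diol ⇐ benzoate-assisted, inverting opening at C1 of the first oxirane (C1–C6) ⇐ Sharpless epoxidation of (cyclohexa-1,4-dienyl)methanol, a dihydro-arene oxide that cannot racemise through an oxepin.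
- Dienol ⇐ Birch reduction of benzyl alcohol: the carbocycle is never built, it is the arene ring, as in the biosynthesis.
- Ring order: arene-derived carbocycle → C1–C6 oxirane (opened trans) → C4–C5 oxirane (opened trans).

Assumption: the presumed biosynthesis is benzyl benzoate → arene 1,2-oxide → trans-1,2-dihydrodiol → second oxirane on the neighbouring C=C (anti to the adjacent hydroxyl) → benzoate attack at the allylic oxirane carbon.

Numbering in all names follows the target: C1 carries CH2O, C6 is its oxygenated neighbour, C4 carries the ring benzoate.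

**Route**

Step 1
Reactants: 1 benzyl alcohol
Product: 2 (cyclohexa-1,4-dien-1-yl)methanol
Conditions: n-BuLi (1.0 equiv), THF, −78 °C; then Li (2.5 equiv), NH3(l), t-BuOH (2.5 equiv), −78 °C; NH4Cl
Reagents that add atoms: none
Why: Birch reduction: the pre-formed lithium alkoxide cannot undergo benzylic C–O hydrogenolysis and behaves as an alkyl-type donor, so the ring is reduced to the 2,5-dihydro isomer with the substituent on a double bond; no stereocentre is formed.

Step 2
Reactants: 2 (cyclohexa-1,4-dien-1-yl)methanol
Product: 4 [(1S,6S)-7-oxabicyclo[4.1.0]hept-3-en-1-yl]methyl benzoate, via epoxy alcohol 3 (not isolated)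
Conditions: Ti(OiPr)4 (5 mol %), L-(+)-diisopropyl tartrate (6 mol %), t-BuOOH (2 equiv), 4 Å molecular sieves, CH2Cl2, −20 °C; then P(OMe)3, −20 °C; then Et3N, DMAP (cat.), PhCOCl, −10 → 0 °C
Reagents that add atoms: tert-butyl hydroperoxide, CC(C)(C)OO; benzoyl chloride, O=C(Cl)c1ccccc1
Why: Katsuki–Sharpless asymmetric epoxidation: the hydroxyl-bound titanium tartrate epoxidises only the allylic trisubstituted C1=C6 bond and, as with 1-cyclohexenylmethanol (about 93% ee), the L-(+)-tartrate gives the (1S,6S)-oxirane; the primary oxygen is then acylated in the same flask, so C6 is set for good and C1 in the sense that step 3 inverts.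

Step 3
Reactants: 4 [(1S,6S)-7-oxabicyclo[4.1.0]hept-3-en-1-yl]methyl benzoate
Product: 6 [(1R,6S)-1,6-dihydroxycyclohex-3-en-1-yl]methyl benzoate, via dioxolanylium ion 5 (not isolated)
Conditions: HClO4 (10 mol %), THF–H2O (5:1), 0 °C → rt
Reagents that add atoms: water, O
Why: acid-catalysed epoxide opening with neighbouring-group participation: the benzoate carbonyl attacks the tertiary oxirane carbon C1 from the face opposite the oxirane oxygen (five-membered dioxolanylium ring, Markovnikov) and water cleaves the cation to the primary benzoate (any tertiary benzoate shifts to the primary oxygen under the same acid), so C1 is inverted to R, C6 is untouched and the trans-diol results.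

Step 4
Reactants: 6 [(1R,6S)-1,6-dihydroxycyclohex-3-en-1-yl]methyl benzoate
Product: 7 [(1R,6S)-1,6-bis(triethylsilyloxy)cyclohex-3-en-1-yl]methyl benzoate
Conditions: Et3SiOTf (2.5 equiv), 2,6-lutidine (4 equiv), CH2Cl2, −78 → 0 °C
Reagents that add atoms: triethylsilyl trifluoromethanesulfonate, CC[Si](CC)(CC)OS(=O)(=O)C(F)(F)F
Why: silyl triflate silylation caps the secondary and the tertiary hydroxyl without touching a stereocentre, so that the later peracid step is ruled by sterics and not by hydrogen bonding.

Step 5
Reactants: 7 [(1R,6S)-1,6-bis(triethylsilyloxy)cyclohex-3-en-1-yl]methyl benzoate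
Product: 8 [(1R,3R,4R,6S)-3,4-dibromo-1,6-bis(triethylsilyloxy)cyclohexyl]methyl benzoate (together with its 3S,4S trans isomer)
Conditions: Br2 (1.05 equiv), NaHCO3 (solid), CH2Cl2, −78 °C
Reagents that add atoms: bromine, BrBr
Why: electrophilic anti addition of bromine to the only C=C gives the trans-dibromide; both trans diastereomers are usable because C3 and C4 become sp2 in the next step.

Step 6
Reactants: 8 [(1R,3R,4R,6S)-3,4-dibromo-1,6-bis(triethylsilyloxy)cyclohexyl]methyl benzoate
Product: 9 [(1R,6S)-1,6-bis(triethylsilyloxy)cyclohexa-2,4-dien-1-yl]methyl benzoate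
Conditions: DBU (5 equiv), toluene, 80 °C
Reagents that add atoms: none
Why: two consecutive anti E2 eliminations (through the allylic bromide), the standard way from 4,5-dibromocyclohexane-1,2-diol derivatives to 5,6-dioxygenated cyclohexa-1,3-dienes; C1 and C6 are not involved and, unlike an arene oxide, this O-silylated trans-dihydrodiol has no oxepin pathway for racemisation.

Step 7
Reactants: 9 [(1R,6S)-1,6-bis(triethylsilyloxy)cyclohexa-2,4-dien-1-yl]methyl benzoate
Product: 11 [(1R,4S,5R,6S)-4-(benzoyloxy)-5-hydroxy-1,6-bis(triethylsilyloxy)cyclohex-2-en-1-yl]methyl benzoate, via vinyl epoxide 10 (not isolated)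
Conditions: PhCO3H (1.0 equiv, freshly prepared, titrated), CH2Cl2, 0 °C; then i-Pr2NEt (20 mol %), 0 → 35 °C
Reagents that add atoms: perbenzoic acid, OOC(=O)c1ccccc1
Why: Proposed new method: Prilezhaev epoxidation followed in the same flask by acidolysis of the vinyl oxirane with the peracid's own by-product (closest known type: anti hydroxy-acyloxylation of alkenes by peracids, and peracid epoxidation/trans opening of trans-5,6-diacyloxycyclohexa-1,3-dienes, which gives the all-trans conduritol B array); the peracid should attack C4=C5 (C2=C3 is shielded on both faces by the fully substituted C1) anti to the C6 silyloxy group, and the ammonium benzoate formed from the released PhCO2H then opens the oxirane by SN2 at allylic C4 from the opposite face, which sets C4–OBz and C5–OH trans to each other and to their neighbours.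

Step 8
Reactants: 11 [(1R,4S,5R,6S)-4-(benzoyloxy)-5-hydroxy-1,6-bis(triethylsilyloxy)cyclohex-2-en-1-yl]methyl benzoate
Product: 12 kweichowenol B, [(1R,4S,5S,6S)-4-(benzoyloxy)-1,5,6-trihydroxycyclohex-2-en-1-yl]methyl benzoate
Conditions: HF·pyridine, pyridine–THF, 0 °C → rt
Reagents that add atoms: none
Why: fluoride cleavage of both Si–O bonds under buffered, weakly acidic conditions that avoid base-induced benzoyl migration round the triol; no stereocentre is touched.

**Compound list**

1 | benzyl alcohol | OCc1ccccc1 | starting material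
2 | (cyclohexa-1,4-dien-1-yl)methanol | OCC1=CCC=CC1 | intermediate
3 | [(1S,6S)-7-oxabicyclo[4.1.0]hept-3-en-1-yl]methanol (epoxy alcohol, formed in the flask in step 2) | OC[C@@]12CC=CC[C@@H]1O2 | intermediate
4 | [(1S,6S)-7-oxabicyclo[4.1.0]hept-3-en-1-yl]methyl benzoate | O=C(OC[C@@]12CC=CC[C@@H]1O2)c1ccccc1 | intermediate
5 | (5R,6S)-6-hydroxy-2-phenyl-1,3-dioxaspiro[4.5]dec-8-en-2-ylium (spiro carbon = C1; new C1–O bond trans to the C6 hydroxyl; formed in the flask in step 3) | [O+]1=C(c2ccccc2)OC[C@@]13CC=CC[C@@H]3O | intermediate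
6 | [(1R,6S)-1,6-dihydroxycyclohex-3-en-1-yl]methyl benzoate (trans-diol) | O=C(OC[C@]1(O)CC=CC[C@@H]1O)c1ccccc1 | intermediate
7 | [(1R,6S)-1,6-bis(triethylsilyloxy)cyclohex-3-en-1-yl]methyl benzoate | O=C(OC[C@]1(O[Si](CC)(CC)CC)CC=CC[C@@H]1O[Si](CC)(CC)CC)c1ccccc1 | intermediate
8 | [(1R,3R,4R,6S)-3,4-dibromo-1,6-bis(triethylsilyloxy)cyclohexyl]methyl benzoate (trans-dibromide; the 3S,4S isomer forms as well) | O=C(OC[C@]1(O[Si](CC)(CC)CC)C[C@@H](Br)[C@H](Br)C[C@@H]1O[Si](CC)(CC)CC)c1ccccc1 | intermediate
9 | [(1R,6S)-1,6-bis(triethylsilyloxy)cyclohexa-2,4-dien-1-yl]methyl benzoate | O=C(OC[C@]1(O[Si](CC)(CC)CC)C=CC=C[C@@H]1O[Si](CC)(CC)CC)c1ccccc1 | intermediate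
10 | [(1R,4R,5R,6S)-4,5-epoxy-1,6-bis(triethylsilyloxy)cyclohex-2-en-1-yl]methyl benzoate (oxirane cis to the C1–O bond, trans to the C6–O bond; formed in the flask in step 7) | O=C(OC[C@]1(O[Si](CC)(CC)CC)C=C[C@H]2O[C@H]2[C@@H]1O[Si](CC)(CC)CC)c1ccccc1 | intermediate
11 | [(1R,4S,5R,6S)-4-(benzoyloxy)-5-hydroxy-1,6-bis(triethylsilyloxy)cyclohex-2-en-1-yl]methyl benzoate | O=C(OC[C@]1(O[Si](CC)(CC)CC)C=C[C@H](OC(=O)c2ccccc2)[C@@H](O)[C@@H]1O[Si](CC)(CC)CC)c1ccccc1 | intermediate
12 | kweichowenol B, [(1R,4S,5S,6S)-4-(benzoyloxy)-1,5,6-trihydroxycyclohex-2-en-1-yl]methyl benzoate | O=C(OC[C@]1(O)C=C[C@H](OC(=O)c2ccccc2)[C@@H](O)[C@@H]1O)c1ccccc1 | target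

**Step count and risks**

Total steps: 8. Longest linear sequence: 8 steps, from benzyl alcohol.

Step 7 is the most likely to fail. The peracid may also attack C2=C3, may attack the wrong face, and benzoate may add at C2 (SN2') instead of C4. Fallback: set out from diene 9 and use osmylation in place of the oxirane. OsO4 (cat.) with N-methylmorpholine N-oxide in acetone–water should add to the less hindered C4=C5 bond anti to the allylic C6–O group and give the cis-4,5-diol F1. A Mitsunobu esterification (PhCO2H, PPh3, diisopropyl azodicarboxylate, THF, 0 °C) at the more reactive allylic C4 hydroxyl then inverts that centre, and the route is rejoined at 11.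

Step 3 is the second risk. Any water attack at C6 instead of C1 gives the enantiomeric diol and lowers the ee, and the acid may also cause a hydride shift to a ketone. Fallback: set out from epoxy alcohol 3, isolated without the in-flask benzoylation, and open it under base. NaOH in t-BuOH–H2O at 70 °C brings about a Payne rearrangement to the spiro-epoxide F2, whose CH2 is attacked by hydroxide to give the triol F3 with the same inversion at C1. Selective benzoylation of the primary hydroxyl (PhCOCl, 2,4,6-collidine, CH2Cl2, −40 °C) returns to 6.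

Step 6 is the third risk. The anti hydrogens next to the fully substituted C1 are hindered, and vinyl bromides or loss of silanol with aromatisation may compete. Fallback: set out from alkene 7 and use radical allylic bromination (N-bromosuccinimide, AIBN, PhCF3, 80 °C). Bromine is taken up mainly at the allyl terminus remote from the substituted carbons, giving the 4-bromo-2-ene F4 and the 3-bromo-4-ene F5. Each needs only one mild E2 (DBU, rt), and both give diene 9.

**Further compounds**

F1 | step 7 | [(1R,4R,5R,6S)-4,5-dihydroxy-1,6-bis(triethylsilyloxy)cyclohex-2-en-1-yl]methyl benzoate (4,5-cis-diol, both hydroxyls trans to the C6–O bond) | O=C(OC[C@]1(O[Si](CC)(CC)CC)C=C[C@@H](O)[C@@H](O)[C@@H]1O[Si](CC)(CC)CC)c1ccccc1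
F2 | step 3 | (3R,4S)-1-oxaspiro[2.5]oct-6-en-4-ol (Payne isomer of 3; spiro carbon = C1) | C1O[C@]12CC=CC[C@@H]2O
F3 | step 3 | (1R,2S)-1-(hydroxymethyl)cyclohex-4-ene-1,2-diol (trans-diol) | OC[C@]1(O)CC=CC[C@@H]1O
F4 | step 6 | [(1R,6S)-4-bromo-1,6-bis(triethylsilyloxy)cyclohex-2-en-1-yl]methyl benzoate (one C4 epimer drawn, both form) | O=C(OC[C@]1(O[Si](CC)(CC)CC)C=C[C@H](Br)C[C@@H]1O[Si](CC)(CC)CC)c1ccccc1
F5 | step 6 | [(1R,6S)-3-bromo-1,6-bis(triethylsilyloxy)cyclohex-4-en-1-yl]methyl benzoate (one C3 epimer drawn, both form) | O=C(OC[C@]1(O[Si](CC)(CC)CC)C[C@@H](Br)C=C[C@@H]1O[Si](CC)(CC)CC)c1ccccc1
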